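**Retrosynthetic overview**
- The side-chain oxirane (C10–C11) is formed last, by reagent-controlled epoxidation of a prenyl alkene; the C1 acetate and the C2/C8 angelates come from stepwise acylation of a chlorotriol.
- The prenyl group comes from cross-metathesis of an allyl group; the key C8–C9 bond comes from asymmetric carbonyl allylation of a ring-bearing 2-substituted acrolein (fragment 1) with B-allyldiisopinocampheylborane (fragment 2).
- The enal comes from the isopropenyl methyl group by ene chlorination, acetate displacement, methanolysis and oxidation.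
- All ring stereocentres derive from (S)-carvone: α'-hydroxylation, Luche reduction, hydroxyl-directed epoxidation, trans-diaxial chloride opening, then inversion at C1 by oxidation and bulky-hydride reduction.
- Ring order: the cyclohexane ring is present from the start; a ring-fused oxirane and then a dioxolane (acetonide) are temporary; the side-chain oxirane is closed in the final step.

Assumption: (S)-(+)-carvone, the (+)-α-pinene-derived B-allyldiisopinocampheylborane solution, angelic acid and the L-sorbose-derived enantiomer of the Shi ketone are bought; locants follow the bisabolane skeleton of the target (ring C1 = CH–OAc, C2 = CH–OAng, C3 = C(OH)CH3, C4 = CHCl, C5 = CH2, C6 = CH bearing C7(=C14H2)–C8–C9–C10–C11), β is the ring face carrying the C6 side chain, α the opposite face, and Ang is (Z)-2-methylbut-2-enoyl.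

**Route**

Step 1
Reactants: 1 (S)-(+)-carvone
Product: 3 trans-6-hydroxycarvone (1α-hydroxy-2-oxo-3-ene), via sodium dienolate 2 (not isolated)
Conditions: NaN(SiMe3)2, THF, −78 °C; then 3-phenyl-2-(phenylsulfonyl)oxaziridine, −78 °C; aq. NH4Cl
Reagents that add atoms: 3-phenyl-2-(phenylsulfonyl)oxaziridine, O=S(=O)(c1ccccc1)N1OC1c1ccccc1
Why: Kinetic α'-deprotonation gives the cross-conjugated dienolate, which the N-sulfonyloxaziridine hydroxylates (Davis enolate oxidation) anti to the neighbouring isopropenyl group; this centre is reset in steps 6 and 7.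

Step 2
Reactants: 3 trans-6-hydroxycarvone
Product: 4 3-ene-1α,2β-diol, (1R,2R,6R)-3-methyl-6-(prop-1-en-2-yl)cyclohex-3-ene-1,2-diol
Conditions: NaBH4, CeCl3·7H2O, MeOH, −78 → 0 °C
Reagents that add atoms: none
Why: Luche 1,2-reduction with axial hydride delivery gives the equatorial 2β-alcohol cis to the C6 substituent, as in carvone → cis-carveol.

Step 3
Reactants: 4 3-ene-1α,2β-diol
Product: 5 3β,4β-epoxy-1α,2β-diol
Conditions: VO(acac)2 (3 mol %), t-BuOOH, CH2Cl2, 0 °C → rt
Reagents that add atoms: tert-butyl hydroperoxide, CC(C)(C)OO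
Why: Vanadium-catalysed hydroxyl-directed epoxidation delivers oxygen syn to the allylic 2β-OH (much faster than the homoallylic 1α-OH can direct) and leaves the isopropenyl group alone, setting C3 and C4 of the oxirane.

Step 4
Reactants: 5 3β,4β-epoxy-1α,2β-diol
Product: 6 4α-chloro-1α,2β,3β-triol
Conditions: LiCl, AcOH, THF, rt
Reagents that add atoms: lithium chloride, [Li+].[Cl-]
Why: Acid-assisted SN2 epoxide opening in which chloride attacks the secondary C4 from the α face (trans-diaxial, Fürst–Plattner, all other substituents equatorial), while tertiary C3 is deactivated by the adjacent carbinol; this sets 4α-Cl and 3β-OH.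

Step 5
Reactants: 6 4α-chloro-1α,2β,3β-triol
Product: 7 4α-chloro-2β,3β-isopropylidenedioxy-1α-ol
Conditions: Me2C(OMe)2, PPTS (cat.), CH2Cl2, rt
Reagents that add atoms: 2,2-dimethoxypropane, COC(C)(C)OC
Why: Acetonide formation under equilibrating conditions selects the cis 2β,3β-diol (cis-fused dioxolane) over the trans 1α,2β pair, leaving only C1–OH free and masking the chlorohydrin against base.

Step 6
Reactants: 7 4α-chloro-2β,3β-isopropylidenedioxy-1α-ol
Product: 8 4α-chloro-2β,3β-isopropylidenedioxy-1-one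
Conditions: Dess–Martin periodinane, pyridine, CH2Cl2, 0 °C → rt
Reagents that add atoms: none
Why: Dess–Martin oxidation of the only free secondary alcohol under buffered conditions avoids conjugation of the β,γ-alkene and β-alkoxy elimination.

Step 7
Reactants: 8 4α-chloro-2β,3β-isopropylidenedioxy-1-one
Product: 9 4α-chloro-2β,3β-isopropylidenedioxy-1β-ol
Conditions: LiBH(s-Bu)3 (L-Selectride), THF, −78 °C; aq. NH4Cl
Reagents that add atoms: none
Why: The bulky hydride attacks equatorially from the α face, away from the axial C3 oxygen and both β α-substituents, giving the axial 1β-alcohol (the isopulegone → neoisopulegol pattern).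

Step 8
Reactants: 9 4α-chloro-2β,3β-isopropylidenedioxy-1β-ol
Product: 10 1β-tert-butyldimethylsilyl ether of 9
Conditions: TBSOTf, 2,6-lutidine, CH2Cl2, 0 °C
Reagents that add atoms: tert-butyldimethylsilyl triflate, CC(C)(C)[Si](C)(C)OS(=O)(=O)C(F)(F)F
Why: Silyl triflate silylation caps the hindered axial alcohol without strong base, so the 1β-alkoxide cannot displace the trans-1,4 chloride.

Step 9
Reactants: 10 1β-silyl ether
Product: 11 8-chloro compound (C7(=C14H2)–C8H2Cl)
Conditions: Ca(OCl)2, CO2 (dry ice), CH2Cl2/H2O, 0 °C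
Reagents that add atoms: calcium hypochlorite, [Ca+2].[O-]Cl.[O-]Cl
Why: Ene-type allylic chlorination by HOCl on the only alkene gives the 2-(chloromethyl)allyl unit by proton loss from the methyl group, as in carvone → 10-chlorocarvone.

Step 10
Reactants: 11 8-chloro compound
Product: 12 8-acetoxy compound
Conditions: KOAc, n-Bu4NI (cat.), DMF, 50 °C
Reagents that add atoms: potassium acetate, CC(=O)[O-].[K+]
Why: SN2 displacement of the primary allylic chloride (SN2' gives the same product); the hindered axial ring chloride does not react.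

Step 11
Reactants: 12 8-acetoxy compound
Product: 13 8-hydroxy compound (allylic alcohol)
Conditions: K2CO3 (cat.), MeOH, rt
Reagents that add atoms: none
Why: Base-catalysed transesterification removes the acetate; the chlorohydrin oxygen is locked in the acetonide and the silyl ether is stable.

Step 12
Reactants: 13 allylic alcohol
Product: 14 8-al (2-substituted acrolein, fragment 1)
Conditions: MnO2, CH2Cl2, rt
Reagents that add atoms: none
Why: MnO2 oxidation is selective for the allylic alcohol and gives the enal under neutral conditions.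

Step 13
Reactants: 14 enal (fragment 1); 15 B-allyldiisopinocampheylborane from (+)-α-pinene (fragment 2)
Product: 17 (8S)-homoallylic alcohol (C8(OH)–C9H2–CH=CH2), via borinate ester 16 (not isolated)
Conditions: Et2O, −78 °C; then NaOH, H2O2, 0 °C → rt
Reagents that add atoms: none
Why: Brown asymmetric allylboration through a chair Zimmerman–Traxler transition state forms the C8–C9 bond under reagent control, giving 8S with this borane enantiomer (same facial sense as with benzaldehyde and methacrolein).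

Step 14
Reactants: 17 (8S)-homoallylic alcohol
Product: 18 (8S)-2β,3β,8-triol (1β-OTBS, 4α-Cl, allyl)
Conditions: AcOH/H2O 4:1, 40 °C
Reagents that add atoms: none
Why: Mild acid hydrolysis cleaves the cis-fused acetonide while the hindered secondary silyl ether survives.

Step 15
Reactants: 18 (8S)-2β,3β,8-triol
Product: 19 (8S)-4α-chloro-1β-silyloxybisabola-7(14),10-diene-2β,3β,8-triol
Conditions: 2-methyl-2-butene (excess), second-generation Grubbs catalyst RuCl2(=CHPh)(PCy3)(H2IMes) (5 mol %), CH2Cl2, 40 °C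
Reagents that add atoms: 2-methyl-2-butene, CC=C(C)C
Why: Olefin cross-metathesis converts the terminal vinyl group into the prenyl alkene; the hindered 1,1-disubstituted alkene does not take part.

Step 16
Reactants: 19 prenyl triol
Product: 20 2β,8-bis-angelate (3β-OH free, 1β-OTBS)
Conditions: angelic acid, 2,4,6-trichlorobenzoyl chloride, Et3N, toluene, rt; then 19, 75 °C
Reagents that add atoms: angelic acid, C/C=C(/C)C(=O)O
Why: Yamaguchi mixed-anhydride esterification without DMAP acylates both secondary hydroxyls with retention of the Z geometry; the tertiary 3β-OH does not react.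

Step 17
Reactants: 20 2β,8-bis-angelate
Product: 21 1β-alcohol
Conditions: HF·pyridine, pyridine, THF, 0 °C → rt
Reagents that add atoms: none
Why: Fluoride desilylation under mildly acidic conditions frees C1–OH without closing the chlorohydrin or moving the esters.

Step 18
Reactants: 21 1β-alcohol
Product: 22 1β-acetate
Conditions: Ac2O, pyridine, DMAP (cat.), CH2Cl2, 0 °C → rt
Reagents that add atoms: acetic anhydride, CC(=O)OC(C)=O
Why: DMAP-catalysed acetylation of the secondary alcohol is fast relative to migration of the hindered angelate, and the tertiary 3β-OH stays free.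

Step 19
Reactants: 22 1β-acetate
Product: 23 target, (1S,2S,3S,4S,6R,8S,10S)-1-acetoxy-2,8-bis(angeloyloxy)-4-chloro-10,11-epoxybisabol-7(14)-en-3-ol (CNP0313121.1)
Conditions: ent-Shi ketone (3 equiv), KHSO5 (Oxone), NaHCO3, MeCN/aq. Na2EDTA, pH 7–8, 0 °C
Reagents that add atoms: potassium peroxymonosulfate, [K+].[O-]S(=O)(=O)OO
Why: Shi asymmetric epoxidation (chiral dioxirane, spiro transition state) oxidises only the electron-rich trisubstituted alkene, the L-series ketone gives 10S, and the near-neutral pH keeps the chlorohydrin from closing.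

**Compound list**

1 | (S)-(+)-carvone | C=C(C)[C@H]1CC=C(C)C(=O)C1 | starting material
2 | sodium cross-conjugated dienolate of 1 | C=C(C)[C@H]1CC=C(C)C([O-])=C1.[Na+] | intermediate
3 | trans-6-hydroxycarvone, (5R,6R)-6-hydroxy-2-methyl-5-(prop-1-en-2-yl)cyclohex-2-en-1-one | C=C(C)[C@H]1CC=C(C)C(=O)[C@@H]1O | intermediate
4 | (1R,2R,6R)-3-methyl-6-(prop-1-en-2-yl)cyclohex-3-ene-1,2-diol (1α,2β-diol) | C=C(C)[C@H]1CC=C(C)[C@@H](O)[C@@H]1O | intermediate
5 | 3β,4β-epoxy-1α,2β-diol (oxirane cis to the 2-OH and the isopropenyl group) | C=C(C)[C@H]1C[C@H]2O[C@@]2(C)[C@@H](O)[C@@H]1O | intermediate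
6 | 4α-chloro-1α,2β,3β-triol | C=C(C)[C@H]1C[C@H](Cl)[C@@](C)(O)[C@@H](O)[C@@H]1O | intermediate
7 | 4α-chloro-2β,3β-isopropylidenedioxy-1α-ol | C=C(C)[C@H]1C[C@H](Cl)[C@@]2(C)OC(C)(C)O[C@H]2[C@@H]1O | intermediate
8 | 4α-chloro-2β,3β-isopropylidenedioxy-1-one | C=C(C)[C@H]1C[C@H](Cl)[C@@]2(C)OC(C)(C)O[C@H]2C1=O | intermediate
9 | 4α-chloro-2β,3β-isopropylidenedioxy-1β-ol | C=C(C)[C@H]1C[C@H](Cl)[C@@]2(C)OC(C)(C)O[C@H]2[C@H]1O | intermediate
10 | 1β-tert-butyldimethylsilyl ether of 9 | C=C(C)[C@H]1C[C@H](Cl)[C@@]2(C)OC(C)(C)O[C@H]2[C@H]1O[Si](C)(C)C(C)(C)C | intermediate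
11 | 8-chloro compound (2-(chloromethyl)allyl side chain) | C=C(CCl)[C@H]1C[C@H](Cl)[C@@]2(C)OC(C)(C)O[C@H]2[C@H]1O[Si](C)(C)C(C)(C)C | intermediate
12 | 8-acetoxy compound | C=C(COC(C)=O)[C@H]1C[C@H](Cl)[C@@]2(C)OC(C)(C)O[C@H]2[C@H]1O[Si](C)(C)C(C)(C)C | intermediate
13 | 8-hydroxy compound (allylic alcohol) | C=C(CO)[C@H]1C[C@H](Cl)[C@@]2(C)OC(C)(C)O[C@H]2[C@H]1O[Si](C)(C)C(C)(C)C | intermediate
14 | 8-al (2-substituted acrolein, fragment 1) | C=C(C=O)[C@H]1C[C@H](Cl)[C@@]2(C)OC(C)(C)O[C@H]2[C@H]1O[Si](C)(C)C(C)(C)C | intermediate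
15 | B-allyldiisopinocampheylborane from (+)-α-pinene (fragment 2) | C=CCB([C@@H]1C[C@@H]2C[C@H]([C@H]1C)C2(C)C)[C@@H]1C[C@@H]2C[C@H]([C@H]1C)C2(C)C | starting material
16 | diisopinocampheylborinate ester of 17 | C=C([C@H](CC=C)OB([C@@H]3C[C@@H]4C[C@H]([C@H]3C)C4(C)C)[C@@H]3C[C@@H]4C[C@H]([C@H]3C)C4(C)C)[C@H]1C[C@H](Cl)[C@@]2(C)OC(C)(C)O[C@H]2[C@H]1O[Si](C)(C)C(C)(C)C | intermediate
17 | (8S)-homoallylic alcohol (acetonide, 1β-OTBS, allyl at C8) | C=C([C@H](CC=C)O)[C@H]1C[C@H](Cl)[C@@]2(C)OC(C)(C)O[C@H]2[C@H]1O[Si](C)(C)C(C)(C)C | intermediate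
18 | (8S)-2β,3β,8-triol (1β-OTBS, 4α-Cl, allyl) | C=C([C@H](CC=C)O)[C@H]1C[C@H](Cl)[C@@](C)(O)[C@@H](O)[C@H]1O[Si](C)(C)C(C)(C)C | intermediate
19 | (8S)-4α-chloro-1β-(tert-butyldimethylsilyloxy)bisabola-7(14),10-diene-2β,3β,8-triol | C=C([C@H](CC=C(C)C)O)[C@H]1C[C@H](Cl)[C@@](C)(O)[C@@H](O)[C@H]1O[Si](C)(C)C(C)(C)C | intermediate
20 | 2β,8-bis-angelate of 19 | C=C([C@H](CC=C(C)C)OC(=O)/C(C)=C\C)[C@H]1C[C@H](Cl)[C@@](C)(O)[C@@H](OC(=O)/C(C)=C\C)[C@H]1O[Si](C)(C)C(C)(C)C | intermediate
21 | 2β,8-bis-angelate 1β,3β-diol | C=C([C@H](CC=C(C)C)OC(=O)/C(C)=C\C)[C@H]1C[C@H](Cl)[C@@](C)(O)[C@@H](OC(=O)/C(C)=C\C)[C@H]1O | intermediate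
22 | 1β-acetate 2β,8-bis-angelate (10,11-alkene) | C=C([C@H](CC=C(C)C)OC(=O)/C(C)=C\C)[C@H]1C[C@H](Cl)[C@@](C)(O)[C@@H](OC(=O)/C(C)=C\C)[C@H]1OC(C)=O | intermediate
23 | CNP0313121.1, (1S,2S,3S,4S,6R,8S,10S)-1-acetoxy-2,8-bis(angeloyloxy)-4-chloro-10,11-epoxybisabol-7(14)-en-3-ol | C=C([C@H](C[C@@H]1OC1(C)C)OC(=O)/C(C)=C\C)[C@H]1C[C@H](Cl)[C@@](C)(O)[C@@H](OC(=O)/C(C)=C\C)[C@H]1OC(C)=O | target

**Totals and risks**

Total steps: 19. Longest linear sequence: 19 steps (1 → 23; 15 is used as purchased).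

Steps most likely to fail:

1. Step 16 (bis-angeloylation). The C2–OH is hindered, forcing conditions can isomerise angelate to tiglate, and warm amine may start to close the chlorohydrin. Fallback: set out from 19 and close the chlorohydrin on purpose with K2CO3 in MeOH to the 3β,4β-epoxy diol F6. Acylate both alkoxides with LiN(SiMe3)2 and angelic anhydride in THF at −78 → 0 °C to the epoxy bis-angelate F7 (a cis epoxy alkoxide cannot undergo Payne rearrangement). Reopen the oxirane with LiCl/AcOH in THF, where trans-diaxial attack at C4 is now also favoured by the electron-withdrawing C2 ester, and rejoin the route at 20.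

2. Step 19 (final epoxidation). The tertiary trans-diaxial chlorohydrin can revert to the ring epoxide if the pH drifts upward, and the stoichiometric-ketone protocol may be slow. Fallback: set out from 22 and silylate the tertiary hydroxyl with TMSOTf/2,6-lutidine at −78 °C to the 3-O-trimethylsilyl ether F8. Run the catalytic Shi epoxidation at pH 10.5 (ent-Shi ketone 0.3 equiv, KHSO5, K2CO3 buffer, MeCN/dimethoxymethane, 0 °C) to the silylated epoxide F9. Remove the silyl group with Bu4NF/AcOH in THF at 0 °C to arrive at 23.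

3. Step 4 (chloride opening of the unprotected epoxy diol). Regiocontrol rests on substrate conformation alone, and the extra free hydroxyl may complicate steps 3 and 4. Fallback: set out from 3 and silylate (TBSCl, imidazole, DMF) to the 1α-silyl ether F1. Reduce with NaBH4/CeCl3·7H2O to the allylic alcohol F2 and epoxidise with VO(acac)2/t-BuOOH to the epoxy alcohol F3. Open F3 with ClTi(Oi-Pr)3 in CH2Cl2, where the titanium alkoxide of the single free hydroxyl chelates the oxirane oxygen and directs chloride to C4, giving the chlorodiol F4. Convert F4 with Me2C(OMe)2/PPTS to the acetonide F5 and remove the silyl group with Bu4NF/AcOH to rejoin the route at 7.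

**Further compounds**

F1 | step 4 | 1α-O-tert-butyldimethylsilyl ether of 3 | C=C(C)[C@H]1CC=C(C)C(=O)[C@@H]1O[Si](C)(C)C(C)(C)C
F2 | step 4 | 1α-silyloxy-3-en-2β-ol | C=C(C)[C@H]1CC=C(C)[C@@H](O)[C@@H]1O[Si](C)(C)C(C)(C)C
F3 | step 4 | 1α-silyloxy-3β,4β-epoxy-2β-ol | C=C(C)[C@H]1C[C@H]2O[C@@]2(C)[C@@H](O)[C@@H]1O[Si](C)(C)C(C)(C)C
F4 | step 4 | 1α-silyloxy-4α-chloro-2β,3β-diol | C=C(C)[C@H]1C[C@H](Cl)[C@@](C)(O)[C@@H](O)[C@@H]1O[Si](C)(C)C(C)(C)C
F5 | step 4 | 1α-silyloxy-4α-chloro-2β,3β-acetonide | C=C(C)[C@H]1C[C@H](Cl)[C@@]2(C)OC(C)(C)O[C@H]2[C@@H]1O[Si](C)(C)C(C)(C)C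
F6 | step 16 | (8S)-3β,4β-epoxy-1β-silyloxybisabola-7(14),10-diene-2β,8-diol | C=C([C@H](CC=C(C)C)O)[C@H]1C[C@H]2O[C@@]2(C)[C@@H](O)[C@H]1O[Si](C)(C)C(C)(C)C
F7 | step 16 | 2β,8-bis-angelate of F6 | C=C([C@H](CC=C(C)C)OC(=O)/C(C)=C\C)[C@H]1C[C@H]2O[C@@]2(C)[C@@H](OC(=O)/C(C)=C\C)[C@H]1O[Si](C)(C)C(C)(C)C
F8 | step 19 | 3-O-trimethylsilyl ether of 22 | C=C([C@H](CC=C(C)C)OC(=O)/C(C)=C\C)[C@H]1C[C@H](Cl)[C@@](C)(O[Si](C)(C)C)[C@@H](OC(=O)/C(C)=C\C)[C@H]1OC(C)=O
F9 | step 19 | 3-O-trimethylsilyl ether of 23 | C=C([C@H](C[C@@H]1OC1(C)C)OC(=O)/C(C)=C\C)[C@H]1C[C@H](Cl)[C@@](C)(O[Si](C)(C)C)[C@@H](OC(=O)/C(C)=C\C)[C@H]1OC(C)=O
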